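The octadienyl chain is cut between C4 (the CH2 next to the trisubstituted alkene) and alkene carbon C3 (chain numbered from the coumarin ether oxygen). C4 is the α-carbon of a latent γ-silyloxy carboxylic acid, so its N-hydroxyphthalimide ester serves as a traceless primary-radical source. C3 is the iodinated carbon of a cis-but-2-ene-1,4-diol unit that already carries the 5-methylcoumarin ring system, its geometry fixed by syn-hydrostannation of butynediol. One nickel-electrocatalytic decarboxylative alkenylation joins both halves with retention of alkene geometry. The C6 hydroperoxide is then installed with inversion from the CBS-derived (R)-alcohol by peroxide displacement.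

Key step: step 12

Remark: chain atoms are numbered as in the target name (C1 = OCH2 to C8 = terminal =CH2). Compounds carrying the 1-ethoxyethyl acetal are mixtures of epimers at the acetal carbon, which is removed in step 15.

Step 1
Reactants: 1 methyl 4-chloro-4-oxobutanoate; 2 isopropenylmagnesium bromide
Product: 3 methyl 5-methyl-4-oxohex-5-enoate
Conditions: CuI (5 mol%), THF, −78 °C, slow addition of 2 (0.95 equiv) to 1
Reagents that add atoms: none
Why: Copper-catalysed acylation of a Grignard reagent by an acid chloride, in which at −78 °C with inverse addition the acyl chloride should be consumed far faster than the methyl ester or the enone formed.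

Step 2
Reactants: 3 methyl 5-methyl-4-oxohex-5-enoate
Product: 4 methyl (4R)-4-hydroxy-5-methylhex-5-enoate
Conditions: (S)-Me-CBS (10 mol%), BH3·SMe2, THF, −20 °C; MeOH quench; used crude
Reagents that add atoms: none
Why: Corey–Bakshi–Shibata reduction in which, with isopropenyl as the large and the CH2CH2CO2Me chain as the small substituent, the (S)-oxazaborolidine should deliver hydride to the face that gives the (R)-carbinol (the later C6), which is silylated crude before it can lactonise.

Step 3
Reactants: 4 methyl (4R)-4-hydroxy-5-methylhex-5-enoate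
Product: 5 methyl (4R)-4-[(tert-butyldimethylsilyl)oxy]-5-methylhex-5-enoate
Conditions: TBSCl, imidazole, DMF, rt
Reagents that add atoms: tert-butyldimethylsilyl chloride, CC(C)(C)[Si](C)(C)Cl
Why: Standard silylation of a secondary allylic alcohol; the silyl ether blocks γ-lactonisation and should survive steps 4, 5 and 12.

Step 4
Reactants: 5 methyl (4R)-4-[(tert-butyldimethylsilyl)oxy]-5-methylhex-5-enoate
Product: 6 (4R)-4-[(tert-butyldimethylsilyl)oxy]-5-methylhex-5-enoic acid
Conditions: LiOH·H2O, THF/MeOH/H2O, 0 °C to rt; then cold 1 M HCl to pH 4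
Reagents that add atoms: lithium hydroxide, [Li+].[OH-]
Why: Saponification of a methyl ester, to which the secondary TBS ether is stable, as it is to brief acidification to pH 4.

Step 5
Reactants: 6 (4R)-4-[(tert-butyldimethylsilyl)oxy]-5-methylhex-5-enoic acid
Product: 7 1,3-dioxoisoindolin-2-yl (4R)-4-[(tert-butyldimethylsilyl)oxy]-5-methylhex-5-enoate
Conditions: N-hydroxyphthalimide, DIC, DMAP (cat.), CH2Cl2, rt
Reagents that add atoms: N-hydroxyphthalimide, O=C1c2ccccc2C(=O)N1O
Why: Carbodiimide (Steglich-type) esterification gives the redox-active N-acyloxyphthalimide needed as radical precursor.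

Step 6
Reactants: 8 1-(2-hydroxy-6-methylphenyl)ethan-1-one
Product: 9 4-hydroxy-5-methyl-2H-chromen-2-one
Conditions: NaH, diethyl carbonate, toluene, 110 °C; then aq. HCl
Reagents that add atoms: diethyl carbonate, CCOC(=O)OCC
Why: Claisen-type C-acylation of the methyl ketone enolate by diethyl carbonate followed by lactonisation onto the phenoxide is the standard 4-hydroxycoumarin synthesis, and the 6′-methyl group ends up at C5.

Step 7
Reactants: 10 but-2-yne-1,4-diol
Product: 11 (2E)-2-(tributylstannyl)but-2-ene-1,4-diol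
Conditions: Bu3SnH, PdCl2(PPh3)2 (1 mol%), THF, rt
Reagents that add atoms: tributyltin hydride, CCCC[SnH](CCCC)CCCC
Why: Palladium-catalysed hydrostannation is a syn addition, so H and Sn end up cis and the two CH2OH groups cis to each other, and the symmetric alkyne poses no regiochemical question.

Step 8
Reactants: 11 (2E)-2-(tributylstannyl)but-2-ene-1,4-diol; 9 4-hydroxy-5-methyl-2H-chromen-2-one
Product: 12 4-{[(2E)-4-hydroxy-3-(tributylstannyl)but-2-en-1-yl]oxy}-5-methyl-2H-chromen-2-one
Conditions: PPh3, DIAD, THF, 0 °C to rt; 11 in excess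
Reagents that add atoms: none
Why: Mitsunobu O-alkylation of the acidic 4-hydroxycoumarin, in which the hydroxyl remote from the bulky Bu3Sn group should be activated preferentially and the excess of diol suppresses double etherification.

Step 9
Reactants: 12 4-{[(2E)-4-hydroxy-3-(tributylstannyl)but-2-en-1-yl]oxy}-5-methyl-2H-chromen-2-one
Product: 13 4-{[(2E)-4-hydroxy-3-iodobut-2-en-1-yl]oxy}-5-methyl-2H-chromen-2-one
Conditions: I2 (1.05 equiv), CH2Cl2, 0 °C
Reagents that add atoms: iodine, II
Why: Iododestannylation of an alkenylstannane is an ipso substitution that proceeds with retention of alkene geometry.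

Step 10
Reactants: 13 4-{[(2E)-4-hydroxy-3-iodobut-2-en-1-yl]oxy}-5-methyl-2H-chromen-2-one
Product: 14 4-{[(2E)-4-(1-ethoxyethoxy)-3-iodobut-2-en-1-yl]oxy}-5-methyl-2H-chromen-2-one
Conditions: ethyl vinyl ether, PPTS (cat.), CH2Cl2, rt
Reagents that add atoms: ethyl vinyl ether, C=COCC
Why: Acid-catalysed addition of the alcohol to the enol ether gives the 1-ethoxyethyl acetal, which should be inert in steps 12 to 14 and is cleaved by mild acid.

Step 11
Reactants: 15 2,3-dimethylbut-2-ene
Product: 17 2-methoxyprop-2-yl hydroperoxide, via acetone O-oxide 16 (not isolated)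
Conditions: O3, MeOH/CH2Cl2, −78 °C; used as a solution
Reagents that add atoms: ozone, [O-][O+]=O; methanol, CO
Why: Criegee ozonolysis of a tetrasubstituted alkene in methanol, in which the carbonyl oxide is trapped by the solvent as the α-methoxy hydroperoxide and acetone is the only co-product.

Step 12
Reactants: 7 1,3-dioxoisoindolin-2-yl (4R)-4-[(tert-butyldimethylsilyl)oxy]-5-methylhex-5-enoate; 14 4-{[(2E)-4-(1-ethoxyethoxy)-3-iodobut-2-en-1-yl]oxy}-5-methyl-2H-chromen-2-one
Product: 18 4-{[(2Z,6R)-6-[(tert-butyldimethylsilyl)oxy]-3-[(1-ethoxyethoxy)methyl]-7-methylocta-2,7-dien-1-yl]oxy}-5-methyl-2H-chromen-2-one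
Conditions: NiCl2·6H2O (10 mol%), 2,2′-bipyridine (10 mol%), AgNO3 (0.3 equiv), DMF, (+)Mg/(−)RVC, undivided cell, constant current, rt; 7 in excess
Reagents that add atoms: none
Why: Cathodic reduction generates low-valent (bpy)Ni at the silver-coated cathode, which inserts into the C3–I bond of 14 with retention, while single-electron reduction of 7 expels phthalimide anion and CO2 and leaves the primary C4 radical. Capture of that radical by the alkenyl–Ni(II) species and reductive elimination from Ni(III) forge the C4–C3 bond. The closest known reaction type is the nickel-electrocatalytic decarboxylative alkenylation of N-hydroxyphthalimide esters with 3-iodoallyl ethers used in modular polyene assembly. No ring is closed and no stereocentre is formed: C6 sits two carbons from the radical site and stays (R), and the Z geometry (the two CH2O groups cis) is inherited from 14 because both organonickel events at C3 are stereoretentive. The step needs chemoselective C–I activation over the allylic C1–O bond of the coumarinyl ether and over the lactone, which the far faster oxidative addition of the alkenyl iodide, the mild cathode potential held by the Ni/ester couple and ending the electrolysis once 14 is consumed should secure. The C4 radical has no cyclisation outlet (only 3-exo or 4-endo paths to C7=C8) and should be trapped by nickel faster than a 1,5-hydrogen shift from the C7 methyl group can occur.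

Step 13
Reactants: 18 4-{[(2Z,6R)-6-[(tert-butyldimethylsilyl)oxy]-3-[(1-ethoxyethoxy)methyl]-7-methylocta-2,7-dien-1-yl]oxy}-5-methyl-2H-chromen-2-one
Product: 19 4-{[(2Z,6R)-3-[(1-ethoxyethoxy)methyl]-6-hydroxy-7-methylocta-2,7-dien-1-yl]oxy}-5-methyl-2H-chromen-2-one
Conditions: TBAF, THF, 0 °C to rt
Reagents that add atoms: none
Why: Fluoride cleaves the secondary TBS ether, while the acetal, the coumarinyl ether and the lactone should be inert to TBAF at this temperature.

Step 14
Reactants: 19 4-{[(2Z,6R)-3-[(1-ethoxyethoxy)methyl]-6-hydroxy-7-methylocta-2,7-dien-1-yl]oxy}-5-methyl-2H-chromen-2-one; 17 2-methoxyprop-2-yl hydroperoxide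
Product: 21 4-{[(2Z,6S)-3-[(1-ethoxyethoxy)methyl]-6-[(2-methoxypropan-2-yl)peroxy]-7-methylocta-2,7-dien-1-yl]oxy}-5-methyl-2H-chromen-2-one, via allylic mesylate 20 (not isolated)
Conditions: Ms2O, Et3N, THF, −40 °C; then 17 (excess), CsOH·H2O, DMF, −40 to 0 °C
Reagents that add atoms: methanesulfonic anhydride, CS(=O)(=O)OS(C)(=O)=O (atoms kept in intermediate 20 only)
Why: SN2 alkylation of a peroxyketal-protected hydroperoxide anion by a secondary sulfonate, in which the mesylate of the (6R)-alcohol, made with the chloride-free anhydride, should be displaced with inversion by the α-effect peroxy anion to set the (6S) C–OO centre.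

Step 15
Reactants: 21 4-{[(2Z,6S)-3-[(1-ethoxyethoxy)methyl]-6-[(2-methoxypropan-2-yl)peroxy]-7-methylocta-2,7-dien-1-yl]oxy}-5-methyl-2H-chromen-2-one
Product: 22 4-{[(2Z,6S)-6-hydroperoxy-3-(hydroxymethyl)-7-methylocta-2,7-dien-1-yl]oxy}-5-methyl-2H-chromen-2-one
Conditions: AcOH/THF/H2O (4:2:1), BHT (trace), rt
Reagents that add atoms: none
Why: Mild aqueous acid hydrolyses both the peroxyketal and the 1-ethoxyethyl acetal, while the allylic hydroperoxide, the allylic aryl ether and the coumarin should survive and C6 is not touched.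

Compound list
1 | methyl 4-chloro-4-oxobutanoate | COC(=O)CCC(Cl)=O | starting material
2 | isopropenylmagnesium bromide (prop-1-en-2-ylmagnesium bromide) | C=C(C)[Mg]Br | starting material
3 | methyl 5-methyl-4-oxohex-5-enoate | C=C(C)C(=O)CCC(=O)OC | intermediate
4 | methyl (4R)-4-hydroxy-5-methylhex-5-enoate | C=C(C)[C@@H](CCC(=O)OC)O | intermediate
5 | methyl (4R)-4-[(tert-butyldimethylsilyl)oxy]-5-methylhex-5-enoate | C=C(C)[C@@H](CCC(=O)OC)O[Si](C)(C)C(C)(C)C | intermediate
6 | (4R)-4-[(tert-butyldimethylsilyl)oxy]-5-methylhex-5-enoic acid | C=C(C)[C@@H](CCC(=O)O)O[Si](C)(C)C(C)(C)C | intermediate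
7 | 1,3-dioxoisoindolin-2-yl (4R)-4-[(tert-butyldimethylsilyl)oxy]-5-methylhex-5-enoate | C=C(C)[C@@H](CCC(=O)ON1C(=O)c2ccccc2C1=O)O[Si](C)(C)C(C)(C)C | intermediate
8 | 1-(2-hydroxy-6-methylphenyl)ethan-1-one (2′-hydroxy-6′-methylacetophenone) | CC(=O)c1c(C)cccc1O | starting material
9 | 4-hydroxy-5-methyl-2H-chromen-2-one | Oc1cc(=O)oc2cccc(C)c12 | intermediate
10 | but-2-yne-1,4-diol | OCC#CCO | starting material
11 | (2E)-2-(tributylstannyl)but-2-ene-1,4-diol | CCCC[Sn](CCCC)(CCCC)/C(=C/CO)CO | intermediate
12 | 4-{[(2E)-4-hydroxy-3-(tributylstannyl)but-2-en-1-yl]oxy}-5-methyl-2H-chromen-2-one | CCCC[Sn](CCCC)(CCCC)/C(=C/COc1cc(=O)oc2cccc(C)c12)CO | intermediate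
13 | 4-{[(2E)-4-hydroxy-3-iodobut-2-en-1-yl]oxy}-5-methyl-2H-chromen-2-one | I/C(=C/COc1cc(=O)oc2cccc(C)c12)CO | intermediate
14 | 4-{[(2E)-4-(1-ethoxyethoxy)-3-iodobut-2-en-1-yl]oxy}-5-methyl-2H-chromen-2-one | I/C(=C/COc1cc(=O)oc2cccc(C)c12)COC(C)OCC | intermediate
15 | 2,3-dimethylbut-2-ene | CC(C)=C(C)C | starting material
16 | acetone O-oxide (carbonyl oxide, not isolated) | CC(C)=[O+][O-] | intermediate
17 | 2-methoxyprop-2-yl hydroperoxide | COC(C)(C)OO | intermediate
18 | 4-{[(2Z,6R)-6-[(tert-butyldimethylsilyl)oxy]-3-[(1-ethoxyethoxy)methyl]-7-methylocta-2,7-dien-1-yl]oxy}-5-methyl-2H-chromen-2-one | C=C(C)[C@@H](CC/C(=C/COc1cc(=O)oc2cccc(C)c12)COC(C)OCC)O[Si](C)(C)C(C)(C)C | intermediate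
19 | 4-{[(2Z,6R)-3-[(1-ethoxyethoxy)methyl]-6-hydroxy-7-methylocta-2,7-dien-1-yl]oxy}-5-methyl-2H-chromen-2-one | C=C(C)[C@@H](CC/C(=C/COc1cc(=O)oc2cccc(C)c12)COC(C)OCC)O | intermediate
20 | 4-{[(2Z,6R)-3-[(1-ethoxyethoxy)methyl]-6-(methanesulfonyloxy)-7-methylocta-2,7-dien-1-yl]oxy}-5-methyl-2H-chromen-2-one (not isolated) | C=C(C)[C@@H](CC/C(=C/COc1cc(=O)oc2cccc(C)c12)COC(C)OCC)OS(C)(=O)=O | intermediate
21 | 4-{[(2Z,6S)-3-[(1-ethoxyethoxy)methyl]-6-[(2-methoxypropan-2-yl)peroxy]-7-methylocta-2,7-dien-1-yl]oxy}-5-methyl-2H-chromen-2-one | C=C(C)[C@H](CC/C(=C/COc1cc(=O)oc2cccc(C)c12)COC(C)OCC)OOC(C)(C)OC | intermediate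
22 | 4-{[(2Z,6S)-6-hydroperoxy-3-(hydroxymethyl)-7-methylocta-2,7-dien-1-yl]oxy}-5-methyl-2H-chromen-2-one | C=C(C)[C@H](CC/C(=C/COc1cc(=O)oc2cccc(C)c12)CO)OO | target

Total step count: 15 (left half steps 1–5, right half steps 6–10, peroxide reagent step 11, union and end game steps 12–15).
Longest linear sequence: 9 steps (1, 2, 3, 4, 5, 12, 13, 14, 15).

Steps most likely to fail

1. Step 14. The peroxy anion may attack the terminal C8 methylene (SN2′) or the mesylate may ionise, which would give the transposed primary peroxide and erode the configuration at C6. E2 elimination to the 5,7-diene and attack of the peroxy anion on the coumarin are further losses. The fallback makes the C6–OO bond by an ene reaction instead of a substitution; it sets out from 14 and comes back at 22. Commercial 5-methylhex-4-enoic acid would be esterified (N-hydroxyphthalimide, DIC) to 1,3-dioxoisoindolin-2-yl 5-methylhex-4-enoate F1 and coupled with 14 under the conditions of step 12 to the prenyl-terminated ether 4-{[(2Z)-3-[(1-ethoxyethoxy)methyl]-7-methylocta-2,6-dien-1-yl]oxy}-5-methyl-2H-chromen-2-one F2. Sensitised photooxygenation (O2, tetraphenylporphyrin, hν, CH2Cl2, 0 °C; Schenck ene reaction at the electron-rich C6=C7 bond) should give, after chromatographic removal of the tertiary C7 hydroperoxide, the racemic acetal-protected secondary hydroperoxide F3. Aqueous acetic acid as in step 15 would then give the racemic target F4, and preparative HPLC on a chiral stationary phase would return the (6S)-enantiomer 22.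

2. Step 12. Low-valent nickel may insert into the allylic C1–O bond of the coumarinyl ether (in 14 or in the product), which would cleave or scramble the ether, and the C4 radical may be lost by a 1,5-hydrogen shift or by reduction. The fallback attaches the coumarin only after the carbon–carbon coupling; it sets out from 11 and comes back at 18. Silylation of the unhindered hydroxyl of 11 (TESCl, imidazole, −20 °C) would give (2E)-4-[(triethylsilyl)oxy]-2-(tributylstannyl)but-2-en-1-ol F5, iododestannylation (I2) the iodide (2E)-2-iodo-4-[(triethylsilyl)oxy]but-2-en-1-ol F6, and ethyl vinyl ether/PPTS its 1-ethoxyethyl ether {[(2E)-4-(1-ethoxyethoxy)-3-iodobut-2-en-1-yl]oxy}triethylsilane F7. Electro-coupling of F7 with 7 as in step 12 (no labile allylic C–O bond present) would give the triply protected diene F8. Buffered HF·pyridine would remove only the primary triethylsilyl group to give the allylic alcohol (2Z,6R)-6-[(tert-butyldimethylsilyl)oxy]-3-[(1-ethoxyethoxy)methyl]-7-methylocta-2,7-dien-1-ol F9, and Mitsunobu etherification with 9 would lead to 18.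

3. Step 8. The two allylic hydroxyls may be discriminated poorly, the cis-diol may cyclodehydrate to a 2,5-dihydrofuran, and the ambident coumarin may react at C3 or at the carbonyl oxygen. The fallback differentiates the hydroxyls by protection before the Mitsunobu reaction; it sets out from 11 and comes back at 14. TBSCl/imidazole would silylate the hydroxyl remote from tin to give (2E)-4-[(tert-butyldimethylsilyl)oxy]-2-(tributylstannyl)but-2-en-1-ol F10, ethyl vinyl ether/PPTS would cap the remaining hydroxyl to give the acetal F11, and TBAF would free the single primary alcohol (2E)-4-(1-ethoxyethoxy)-3-(tributylstannyl)but-2-en-1-ol F12. Mitsunobu etherification of F12 with 9 (only one hydroxyl, no cyclisation possible) would give the coumarinyl ether 4-{[(2E)-4-(1-ethoxyethoxy)-3-(tributylstannyl)but-2-en-1-yl]oxy}-5-methyl-2H-chromen-2-one F13, and iododestannylation with I2 would give 14.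

Further compounds
F1 | step 14 | 1,3-dioxoisoindolin-2-yl 5-methylhex-4-enoate | CC(C)=CCCC(=O)ON1C(=O)c2ccccc2C1=O
F2 | step 14 | 4-{[(2Z)-3-[(1-ethoxyethoxy)methyl]-7-methylocta-2,6-dien-1-yl]oxy}-5-methyl-2H-chromen-2-one | CC(C)=CCC/C(=C/COc1cc(=O)oc2cccc(C)c12)COC(C)OCC
F3 | step 14 | rac-4-{[(2Z)-3-[(1-ethoxyethoxy)methyl]-6-hydroperoxy-7-methylocta-2,7-dien-1-yl]oxy}-5-methyl-2H-chromen-2-one | C=C(C)C(CC/C(=C/COc1cc(=O)oc2cccc(C)c12)COC(C)OCC)OO
F4 | step 14 | rac-4-{[(2Z)-6-hydroperoxy-3-(hydroxymethyl)-7-methylocta-2,7-dien-1-yl]oxy}-5-methyl-2H-chromen-2-one | C=C(C)C(CC/C(=C/COc1cc(=O)oc2cccc(C)c12)CO)OO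
F5 | step 12 | (2E)-4-[(triethylsilyl)oxy]-2-(tributylstannyl)but-2-en-1-ol | CCCC[Sn](CCCC)(CCCC)/C(=C/CO[Si](CC)(CC)CC)CO
F6 | step 12 | (2E)-2-iodo-4-[(triethylsilyl)oxy]but-2-en-1-ol | I/C(=C/CO[Si](CC)(CC)CC)CO
F7 | step 12 | {[(2E)-4-(1-ethoxyethoxy)-3-iodobut-2-en-1-yl]oxy}triethylsilane | I/C(=C/CO[Si](CC)(CC)CC)COC(C)OCC
F8 | step 12 | tert-butyl{[(3R,6Z)-6-[(1-ethoxyethoxy)methyl]-2-methyl-8-[(triethylsilyl)oxy]octa-1,6-dien-3-yl]oxy}dimethylsilane | C=C(C)[C@@H](CC/C(=C/CO[Si](CC)(CC)CC)COC(C)OCC)O[Si](C)(C)C(C)(C)C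
F9 | step 12 | (2Z,6R)-6-[(tert-butyldimethylsilyl)oxy]-3-[(1-ethoxyethoxy)methyl]-7-methylocta-2,7-dien-1-ol | C=C(C)[C@@H](CC/C(=C/CO)COC(C)OCC)O[Si](C)(C)C(C)(C)C
F10 | step 8 | (2E)-4-[(tert-butyldimethylsilyl)oxy]-2-(tributylstannyl)but-2-en-1-ol | CCCC[Sn](CCCC)(CCCC)/C(=C/CO[Si](C)(C)C(C)(C)C)CO
F11 | step 8 | tert-butyl{[(2E)-4-(1-ethoxyethoxy)-3-(tributylstannyl)but-2-en-1-yl]oxy}dimethylsilane | CCCC[Sn](CCCC)(CCCC)/C(=C/CO[Si](C)(C)C(C)(C)C)COC(C)OCC
F12 | step 8 | (2E)-4-(1-ethoxyethoxy)-3-(tributylstannyl)but-2-en-1-ol | CCCC[Sn](CCCC)(CCCC)/C(=C/CO)COC(C)OCC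
F13 | step 8 | 4-{[(2E)-4-(1-ethoxyethoxy)-3-(tributylstannyl)but-2-en-1-yl]oxy}-5-methyl-2H-chromen-2-one | CCCC[Sn](CCCC)(CCCC)/C(=C/COc1cc(=O)oc2cccc(C)c12)COC(C)OCC
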